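Take the amber run and carry one reading from it into the flask.

| flask | free monomer | transfer agent | pre-initiator | remark | time |
|---|---|---|---|---|---|
| amber | 1.2 M | 0.75 M | 11 mM | run made earlier |  |
| flask | 2.5 M | 0.750 M | 11 mM |  | 15 min |

- amber (time / min: monomer in chains / %, free monomer / %): 0.250: 0.8, 96.8; 0.417: 0, 96.3; 0.667: 0, 92.1; 1.00: 4.5, 87.2; 2.00: 8.3, 73.6; 3.00: 12.7, 60.1

(standard deviation of a reading: 1 percentage point)

- the average divides the monomer in chains by the number of chains begun, living and dead together
- on the list of suspects stand: free monomer + initiator -> living end + monomer in chains; free monomer + living end -> monomer in chains + living end; living end + transfer agent -> dead chain; pre-initiator <-> initiator; free monomer -> uncatalysed product; living end -> dead end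
- the earlier runs do not show the number of chains; that part of a forecast is a guess

- whether the average number of monomer units in a chain (chains begun, living or dead) reaches 20 by 15 min (yes / no)
- average number of monomer units in a chain (chains begun, living or dead) at 15 min

By 3.00 min the amber run has lost free monomer at 0.170 min⁻¹, and 31.8% of that loss is found in chains; this reading is the chain share, the part of the lost free monomer that becomes monomer in chains, which is the selectivity of growth against the uncatalysed path. My own reckoning freezes it: monomer in chains climbs steadily through that run, so I take the living ends as constant, and then both paths run in proportion to free monomer and the share carries over to the flask's richer charge. In the flask, free monomer therefore starts passing into chains at 0.0541 min⁻¹ of what is present, and the slowing in this reckoning is the falling free monomer, a factor of 0.0781 at 15 min. Summed over the run, that puts 29.3% of the charge into chains. The number of chains is a guess: one per pre-initiator gives an average of 66.7, more than the 20 wanted.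

The forecast says yes, with an average of 80 (from 45 to 200), higher than my figure, and it reads the amber run as showing that “living ends are not visibly dying yet”.

The flask answers yes: its average passes 20 at 0.914 min and stands at 45.5 at 15 min, lower than the forecast, with monomer in chains at 20.0% of the charge where the frozen share on the reacted free monomer gives 27.2%.

    free monomer + initiator → living end + monomer in chains (k = 0.0350 L mol⁻¹ s⁻¹)
    free monomer + living end → monomer in chains + living end, rate k2*[living end]*[free monomer] (k = 0.420 L mol⁻¹ s⁻¹)
    living end + transfer agent → dead chain (kL = 0.0120 L mol⁻¹ s⁻¹)
    pre-initiator ⇌ initiator (K = 16.0, k = 0.0110 s⁻¹)
    free monomer → uncatalysed product (k = 0.00180 s⁻¹)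
    living end → dead end (k = 0.00650 s⁻¹)

Up to 1.50 min, with living ends at 0.00324 M, growth ran beside the uncatalysed path and the flask's chain share was 32.8%, against the 31.8% read from the amber run. By 7.50 min living ends were down to 2.15 × 10⁻⁴ M and monomer in chains had reached 19.7%, against 20.0% at 15.0 min, while over that same stretch the uncatalysed path ran on and took uncatalysed product from 47.2% to 65.4%.

All runs stem from a simulated flask on assumed constants, and the scatter is random.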